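**Plan**

- Retrosynthetic cuts, in order: (a) the bond from ring carbon C6 to the allylic chain carbon C1′, which also traces the ring methyl back to the CH2CO2H arm of homogentisic acid; (b) C1′–O, the diphosphate coming from the allylic alcohol; (c) C8′–C9′, which divides the C20 chain into a geraniol-derived C1′–C8′ bromide and a nerol-derived C9′–C16′ sulfone diol.
- Forward order: the chain is joined at C8′–C9′ by sulfone alkylation, the sulfone is excised, C1′ is activated as chloride and then diphosphate, and the ring is attached last. No ring is built; the quinone arises by oxidation of the quinol formed in the key step.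
- Stereochemistry: C10′ and C11′ come from Sharpless asymmetric epoxidation of nerol with L-(+)-tartrate, followed by a Payne rearrangement that inverts the future C10′. The 2′E and 6′E olefins are those of geraniol.
- Enabling feature: the ring is a 1,4-dioxygenated six-membered carbocycle whose C1 oxygen is flanked by the C2 methyl and the C6 allyl chain. This is the 2-methyl-6-prenylquinol pattern that homogentisate prenyltransferases assemble, and C1′ is allylic to the C2′=C3′ olefin, so its diphosphate can ionise in the enzyme.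

Key step: step 12

Assumption: the prenyltransferase is obtained by heterologous expression and used as a membrane preparation, so it is treated as a catalyst; the starting materials 1, 5 and 16 are commercial.

**Route**

Step 1
Reactants: 1 geraniol [(2E)-3,7-dimethylocta-2,6-dien-1-ol]
Product: 2 tert-butyl{[(2E)-3,7-dimethylocta-2,6-dien-1-yl]oxy}dimethylsilane
Conditions: TBSCl, imidazole, DMF, 0 °C to rt
Reagents that add atoms: tert-butyldimethylsilyl chloride, CC(C)(C)[Si](C)(C)Cl
Why: Imidazole-promoted silylation of the primary allylic alcohol is a standard protection that masks the C1′ hydroxyl against the later oxidation and organolithium steps and creates no stereocentre.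

Step 2
Reactants: 2 tert-butyl{[(2E)-3,7-dimethylocta-2,6-dien-1-yl]oxy}dimethylsilane
Product: 3 (2E,6E)-8-[(tert-butyldimethylsilyl)oxy]-2,6-dimethylocta-2,6-dien-1-ol
Conditions: SeO2 (cat.), t-BuOOH, salicylic acid (cat.), CH2Cl2, 0 °C to rt
Reagents that add atoms: tert-butyl hydroperoxide, CC(C)(C)OO (oxygen relayed by catalytic SeO2, O=[Se]=O)
Why: SeO2-catalysed allylic oxidation (ene reaction then [2,3]-sigmatropic shift) should attack the (E)-methyl of the distal, more electron-rich trisubstituted olefin, because the proximal olefin is deactivated by its allylic oxygen, and should give the (E)-allylic alcohol.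

Step 3
Reactants: 3 (2E,6E)-8-[(tert-butyldimethylsilyl)oxy]-2,6-dimethylocta-2,6-dien-1-ol
Product: 4 tert-butyl{[(2E,6E)-8-bromo-3,7-dimethylocta-2,6-dien-1-yl]oxy}dimethylsilane
Conditions: CBr4, PPh3, CH2Cl2, 0 °C
Reagents that add atoms: carbon tetrabromide, BrC(Br)(Br)Br
Why: Appel bromination converts the primary allylic alcohol into the bromide by SN2 displacement of the oxyphosphonium group under neutral conditions that spare the silyl ether and both olefin geometries.

Step 4
Reactants: 5 nerol [(2Z)-3,7-dimethylocta-2,6-dien-1-ol]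
Product: 6 [(2S,3R)-3-methyl-3-(4-methylpent-3-en-1-yl)oxiran-2-yl]methanol
Conditions: Ti(OiPr)4 (cat.), L-(+)-diethyl tartrate (cat.), t-BuOOH, 4 Å MS, CH2Cl2, −20 °C
Reagents that add atoms: tert-butyl hydroperoxide, CC(C)(C)OO
Why: Sharpless asymmetric epoxidation oxidises only the allylic-alcohol olefin, and with L-(+)-tartrate it should deliver oxygen to the face of the (Z)-olefin that gives the (2S,3R)-epoxide, which sets the future C11′ in its final sense and the future C10′ in the sense that the next step inverts.

Step 5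
Reactants: 6 [(2S,3R)-3-methyl-3-(4-methylpent-3-en-1-yl)oxiran-2-yl]methanol
Product: 8 (2S,3R)-3,7-dimethyl-1-(phenylsulfanyl)oct-6-ene-2,3-diol, via (2R)-6-methyl-2-[(2R)-oxiran-2-yl]hept-5-en-2-ol 7 (not isolated)
Conditions: PhSH (slow addition), NaOH (0.5 M aq), t-BuOH, reflux, N2
Reagents that add atoms: thiophenol, Sc1ccccc1
Why: Under Payne rearrangement conditions the C1 alkoxide opens the epoxide at C2 with inversion to give terminal epoxide 7, which thiolate captures at its unhindered CH2, so the future C10′ is inverted to the required configuration while the future C11′ keeps its oxygen with retention.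

Step 6
Reactants: 8 (2S,3R)-3,7-dimethyl-1-(phenylsulfanyl)oct-6-ene-2,3-diol
Product: 9 (2S,3R)-3,7-dimethyl-1-(phenylsulfonyl)oct-6-ene-2,3-diol
Conditions: (NH4)6Mo7O24·4H2O (cat.), 30% H2O2, EtOH, 0 °C to rt
Reagents that add atoms: hydrogen peroxide, OO
Why: Molybdate-catalysed peroxide oxidation of a sulfide to the sulfone is much faster than epoxidation of the isolated trisubstituted olefin and leaves the diol and both stereocentres untouched.

Step 7
Reactants: 9 (2S,3R)-3,7-dimethyl-1-(phenylsulfonyl)oct-6-ene-2,3-diol; 4 tert-butyl{[(2E,6E)-8-bromo-3,7-dimethylocta-2,6-dien-1-yl]oxy}dimethylsilane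
Product: 11 (6R,7S,10E,14E)-16-[(tert-butyldimethylsilyl)oxy]-2,6,10,14-tetramethyl-8-(phenylsulfonyl)hexadeca-2,10,14-triene-6,7-diol (both C8 epimers), via trilithiated sulfone diol 10 (not isolated)
Conditions: n-BuLi (3.1 equiv), THF–DMPU, −78 to −30 °C; then 4, −78 to −20 °C; then H2O
Reagents that add atoms: none
Why: Alkylation of the α-sulfonyl carbanion of a β-hydroxy sulfone polyanion, whose lithium alkoxides cannot leave and are poor nucleophiles at low temperature, should proceed by SN2 attack on the primary allylic bromide and form the C8′–C9′ bond without touching C10′ or C11′, the new sulfonyl-bearing centre being of no consequence because the sulfone is removed next.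

Step 8
Reactants: 11 (6R,7S,10E,14E)-16-[(tert-butyldimethylsilyl)oxy]-2,6,10,14-tetramethyl-8-(phenylsulfonyl)hexadeca-2,10,14-triene-6,7-diol
Product: 12 (6R,7R,10E,14E)-16-[(tert-butyldimethylsilyl)oxy]-2,6,10,14-tetramethylhexadeca-2,10,14-triene-6,7-diol
Conditions: Na/Hg (6% Na), Na2HPO4, MeOH–THF, −20 °C
Reagents that add atoms: none
Why: Reductive desulfonylation by electron transfer from sodium amalgam in buffered methanol replaces the sulfonyl group by hydrogen, and because the β-oxygen is a free hydroxyl and not an ester, Julia-type elimination should be minor.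

Step 9
Reactants: 12 (6R,7R,10E,14E)-16-[(tert-butyldimethylsilyl)oxy]-2,6,10,14-tetramethylhexadeca-2,10,14-triene-6,7-diol
Product: 13 (2E,6E,10R,11R)-3,7,11,15-tetramethylhexadeca-2,6,14-triene-1,10,11-triol
Conditions: TBAF, THF, 0 °C to rt
Reagents that add atoms: none
Why: Fluoride-mediated cleavage of the silyl ether frees the primary allylic alcohol without affecting the diol or the olefins.

Step 10
Reactants: 13 (2E,6E,10R,11R)-3,7,11,15-tetramethylhexadeca-2,6,14-triene-1,10,11-triol
Product: 14 (6R,7R,10E,14E)-16-chloro-2,6,10,14-tetramethylhexadeca-2,10,14-triene-6,7-diol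
Conditions: NCS, Me2S, CH2Cl2, −40 to 0 °C
Reagents that add atoms: N-chlorosuccinimide, ClN1C(=O)CCC1=O
Why: The Corey–Kim reagent converts allylic alcohols into chlorides through an alkoxysulfonium salt that chloride displaces by SN2 only at the activated allylic carbon, whereas any sulfonium salt formed at the hindered secondary hydroxyl should revert to the alcohol on aqueous work-up and the tertiary hydroxyl should not react.

Step 11
Reactants: 14 (6R,7R,10E,14E)-16-chloro-2,6,10,14-tetramethylhexadeca-2,10,14-triene-6,7-diol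
Product: 15 (2E,6E,10R,11R)-10,11-dihydroxy-3,7,11,15-tetramethylhexadeca-2,6,14-trien-1-yl diphosphate
Conditions: (n-Bu4N)3HP2O7, MeCN, rt; then cation exchange (resin in NH4+ form, aq NH4HCO3), cellulose chromatography
Reagents that add atoms: tris(tetrabutylammonium) hydrogen diphosphate, CCCC[N+](CCCC)(CCCC)CCCC.CCCC[N+](CCCC)(CCCC)CCCC.CCCC[N+](CCCC)(CCCC)CCCC.OP(=O)([O-])OP(=O)([O-])[O-]
Why: SN2 displacement of a primary allylic chloride by the hydrogen diphosphate trianion in acetonitrile is the standard route to allylic diphosphates and should tolerate the free diol, whose hydroxyls are not nucleophilic under these neutral conditions.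

Step 12
Reactants: 15 (2E,6E,10R,11R)-10,11-dihydroxy-3,7,11,15-tetramethylhexadeca-2,6,14-trien-1-yl diphosphate; 16 homogentisic acid [(2,5-dihydroxyphenyl)acetic acid]
Product: 18 2-[(2E,6E,10R,11R)-10,11-dihydroxy-3,7,11,15-tetramethylhexadeca-2,6,14-trien-1-yl]-6-methylcyclohexa-2,5-diene-1,4-dione, via quinol 2-[(2E,6E,10R,11R)-10,11-dihydroxy-3,7,11,15-tetramethylhexadeca-2,6,14-trien-1-yl]-6-methylbenzene-1,4-diol 17 (not isolated)
Conditions: 16 (2 equiv), recombinant homogentisate geranylgeranyltransferase (membrane-bound aromatic prenyltransferase of the UbiA family, membrane fraction), MgCl2, Tris-HCl pH 7.6, 30 °C, N2; EtOAc extraction; then Ag2O, Et2O, rt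
Reagents that add atoms: none
Why: Proposed new method: homogentisate prenyltransferases have so far been run with unfunctionalised all-trans prenyl diphosphates, so acceptance of the diol-bearing donor 15 is argued from the mechanism of the native reaction with geranylgeranyl diphosphate, the closest known reaction type. Mg2+ held by the Asp-rich motifs binds the diphosphate of 15, ionisation at C1′ gives an allyl cation–diphosphate ion pair stabilised by the C2′=C3′ olefin, and ring carbon C3 of homogentisate (ortho to its C2 hydroxyl) attacks C1′ in an enzyme-templated Friedel–Crafts alkylation that is coupled to loss of CO2 from the CH2CO2H arm, which becomes the ring methyl of quinol 17. No ring is closed and no stereocentre is formed; the C10′ and C11′ carbinols sit nine and ten bonds from the reacting carbon in the part of the chain that lies along the lipid-facing tunnel, for which enzymes of this family accept donors from C15 to C45, so the diol should cost affinity but not block turnover. The step needs C- over O-alkylation, attack at the single ring position between the phenol and a hydrogen (which gives the 2-methyl-6-alkyl pattern that electrophilic or conjugate additions to toluquinone derivatives do not favour), retention of the 2′E geometry, and no cation–olefin cyclisation or capture by the diol. These are secured by the enzyme, which anchors the carboxylate arm so that only C3 faces C1′ of a tightly paired cation shielded from water, and by the substrate, whose only ionisable group is the primary allylic diphosphate and whose hydroxyls are remote from C1′. Ag2O should then oxidise the air-sensitive quinol 17 to quinone 18 without touching the diol or the olefins.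

**Compound list**

1 | geraniol [(2E)-3,7-dimethylocta-2,6-dien-1-ol] | CC(C)=CCC/C(C)=C/CO | starting material
2 | tert-butyl{[(2E)-3,7-dimethylocta-2,6-dien-1-yl]oxy}dimethylsilane | CC(C)=CCC/C(C)=C/CO[Si](C)(C)C(C)(C)C | intermediate
3 | (2E,6E)-8-[(tert-butyldimethylsilyl)oxy]-2,6-dimethylocta-2,6-dien-1-ol | OC/C(C)=C/CC/C(C)=C/CO[Si](C)(C)C(C)(C)C | intermediate
4 | tert-butyl{[(2E,6E)-8-bromo-3,7-dimethylocta-2,6-dien-1-yl]oxy}dimethylsilane | BrC/C(C)=C/CC/C(C)=C/CO[Si](C)(C)C(C)(C)C | intermediate
5 | nerol [(2Z)-3,7-dimethylocta-2,6-dien-1-ol] | CC(C)=CCC/C(C)=C\CO | starting material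
6 | [(2S,3R)-3-methyl-3-(4-methylpent-3-en-1-yl)oxiran-2-yl]methanol | OC[C@@H]1O[C@]1(C)CCC=C(C)C | intermediate
7 | (2R)-6-methyl-2-[(2R)-oxiran-2-yl]hept-5-en-2-ol | CC(C)=CCC[C@@](C)(O)[C@H]1CO1 | intermediate (not isolated)
8 | (2S,3R)-3,7-dimethyl-1-(phenylsulfanyl)oct-6-ene-2,3-diol | CC(C)=CCC[C@@](C)(O)[C@H](O)CSc1ccccc1 | intermediate
9 | (2S,3R)-3,7-dimethyl-1-(phenylsulfonyl)oct-6-ene-2,3-diol | CC(C)=CCC[C@@](C)(O)[C@H](O)CS(=O)(=O)c1ccccc1 | intermediate
10 | trilithiated sulfone diol (C1 carbanion and both alkoxides of 9 as lithium derivatives) | CC(C)=CCC[C@@](C)(O[Li])[C@H](O[Li])C([Li])S(=O)(=O)c1ccccc1 | intermediate (not isolated)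
11 | (6R,7S,10E,14E)-16-[(tert-butyldimethylsilyl)oxy]-2,6,10,14-tetramethyl-8-(phenylsulfonyl)hexadeca-2,10,14-triene-6,7-diol (both C8 epimers) | CC(C)=CCC[C@@](C)(O)[C@H](O)C(C/C(C)=C/CC/C(C)=C/CO[Si](C)(C)C(C)(C)C)S(=O)(=O)c1ccccc1 | intermediate
12 | (6R,7R,10E,14E)-16-[(tert-butyldimethylsilyl)oxy]-2,6,10,14-tetramethylhexadeca-2,10,14-triene-6,7-diol | CC(C)=CCC[C@@](C)(O)[C@H](O)CC/C(C)=C/CC/C(C)=C/CO[Si](C)(C)C(C)(C)C | intermediate
13 | (2E,6E,10R,11R)-3,7,11,15-tetramethylhexadeca-2,6,14-triene-1,10,11-triol | CC(C)=CCC[C@@](C)(O)[C@H](O)CC/C(C)=C/CC/C(C)=C/CO | intermediate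
14 | (6R,7R,10E,14E)-16-chloro-2,6,10,14-tetramethylhexadeca-2,10,14-triene-6,7-diol | CC(C)=CCC[C@@](C)(O)[C@H](O)CC/C(C)=C/CC/C(C)=C/CCl | intermediate
15 | (2E,6E,10R,11R)-10,11-dihydroxy-3,7,11,15-tetramethylhexadeca-2,6,14-trien-1-yl diphosphate (handled as its ammonium salt; drawn as the acid) | CC(C)=CCC[C@@](C)(O)[C@H](O)CC/C(C)=C/CC/C(C)=C/COP(=O)(O)OP(=O)(O)O | intermediate
16 | homogentisic acid [(2,5-dihydroxyphenyl)acetic acid] | OC(=O)Cc1cc(O)ccc1O | starting material
17 | 2-[(2E,6E,10R,11R)-10,11-dihydroxy-3,7,11,15-tetramethylhexadeca-2,6,14-trien-1-yl]-6-methylbenzene-1,4-diol | CC(C)=CCC[C@@](C)(O)[C@H](O)CC/C(C)=C/CC/C(C)=C/Cc1cc(O)cc(C)c1O | intermediate (not isolated)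
18 | 2-[(2E,6E,10R,11R)-10,11-dihydroxy-3,7,11,15-tetramethylhexadeca-2,6,14-trien-1-yl]-6-methylcyclohexa-2,5-diene-1,4-dione | CC(C)=CCC[C@@](C)(O)[C@H](O)CC/C(C)=C/CC/C(C)=C/CC1=CC(=O)C=C(C)C1=O | target

**Step count and risks**

Total steps: 12. Longest linear sequence: 9 steps (steps 4 to 12 from nerol 5; the line from geraniol 1 through steps 1 to 3 and 7 to 12 is equally long).

Steps most likely to fail:

1. Step 12 (bears the label "Proposed new method:"). The polar diol may prevent binding or turnover of donor 15 in the hydrophobic chain tunnel, or the membrane enzyme may lose activity at preparative substrate loading. The fallback uses known chemistry, sets out from chloride 14 and comes back to the route at target 18. Sodium 4-methoxy-2-methylphenoxide (from commercial 4-methoxy-2-methylphenol and NaH in toluene, with NaI as catalyst) is C-alkylated by 14 at its only free ortho position, which should give 2-[(2E,6E,10R,11R)-10,11-dihydroxy-3,7,11,15-tetramethylhexadeca-2,6,14-trien-1-yl]-4-methoxy-6-methylphenol F1. Oxidative demethylation of F1 with PhI(OAc)2 in aqueous MeCN at 0 °C should then give 18.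

2. Step 7. The trilithiated sulfone may be too poorly soluble or too weakly nucleophilic, and O-alkylation of the alkoxides or base-induced loss of HBr from 4 may compete. The fallback sets out from sulfone diol 9 and comes back at triol 13.
   - The diol is masked with 2,2-dimethoxypropane and PPTS as (4R,5S)-2,2,4-trimethyl-4-(4-methylpent-3-en-1-yl)-5-[(phenylsulfonyl)methyl]-1,3-dioxolane F2.
   - Its monolithio derivative (n-BuLi, THF, −78 °C) is alkylated with 4, which should give tert-butyl{[(2E,6E)-3,7-dimethyl-9-(phenylsulfonyl)-9-[(4S,5R)-2,2,5-trimethyl-5-(4-methylpent-3-en-1-yl)-1,3-dioxolan-4-yl]nona-2,6-dien-1-yl]oxy}dimethylsilane F3.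
   - Dilute aqueous HCl in THF removes the acetonide and the silyl ether together to give (2E,6E,10S,11R)-3,7,11,15-tetramethyl-9-(phenylsulfonyl)hexadeca-2,6,14-triene-1,10,11-triol F4.
   - Na/Hg in buffered MeOH then removes the sulfone to give 13.

3. Step 5. Thiolate may open epoxide 6 directly at C2, or the Payne equilibrium may lie too far on the side of 6, so that regioisomeric sulfides form. The fallback sets out from nerol 5 and comes back at sulfide diol 8; it inverts the tertiary carbon with water instead of inverting C2.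
   - Sharpless epoxidation of 5 with D-(−)-diethyl tartrate should give [(2R,3S)-3-methyl-3-(4-methylpent-3-en-1-yl)oxiran-2-yl]methanol F5.
   - Hydrolysis with dilute HClO4 in THF–H2O, with inversion at the tertiary epoxide carbon, should give (2R,3R)-3,7-dimethyloct-6-ene-1,2,3-triol F6.
   - Selective sulfonylation of the primary hydroxyl (TsCl, Et3N, Bu2SnO cat.) gives (2R,3R)-2,3-dihydroxy-3,7-dimethyloct-6-en-1-yl 4-methylbenzenesulfonate F7.
   - Displacement with PhSNa in DMF gives 8.

**Further compounds**

F1 | step 12 | 2-[(2E,6E,10R,11R)-10,11-dihydroxy-3,7,11,15-tetramethylhexadeca-2,6,14-trien-1-yl]-4-methoxy-6-methylphenol | CC(C)=CCC[C@@](C)(O)[C@H](O)CC/C(C)=C/CC/C(C)=C/Cc1cc(OC)cc(C)c1O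
F2 | step 7 | (4R,5S)-2,2,4-trimethyl-4-(4-methylpent-3-en-1-yl)-5-[(phenylsulfonyl)methyl]-1,3-dioxolane | CC(C)=CCC[C@@]1(C)OC(C)(C)O[C@@H]1CS(=O)(=O)c1ccccc1
F3 | step 7 | tert-butyl{[(2E,6E)-3,7-dimethyl-9-(phenylsulfonyl)-9-[(4S,5R)-2,2,5-trimethyl-5-(4-methylpent-3-en-1-yl)-1,3-dioxolan-4-yl]nona-2,6-dien-1-yl]oxy}dimethylsilane | CC(C)=CCC[C@@]1(C)OC(C)(C)O[C@@H]1C(C/C(C)=C/CC/C(C)=C/CO[Si](C)(C)C(C)(C)C)S(=O)(=O)c1ccccc1
F4 | step 7 | (2E,6E,10S,11R)-3,7,11,15-tetramethyl-9-(phenylsulfonyl)hexadeca-2,6,14-triene-1,10,11-triol | CC(C)=CCC[C@@](C)(O)[C@H](O)C(C/C(C)=C/CC/C(C)=C/CO)S(=O)(=O)c1ccccc1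
F5 | step 5 | [(2R,3S)-3-methyl-3-(4-methylpent-3-en-1-yl)oxiran-2-yl]methanol | OC[C@H]1O[C@@]1(C)CCC=C(C)C
F6 | step 5 | (2R,3R)-3,7-dimethyloct-6-ene-1,2,3-triol | CC(C)=CCC[C@@](C)(O)[C@H](O)CO
F7 | step 5 | (2R,3R)-2,3-dihydroxy-3,7-dimethyloct-6-en-1-yl 4-methylbenzenesulfonate | CC(C)=CCC[C@@](C)(O)[C@H](O)COS(=O)(=O)c1ccc(C)cc1
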